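Retrosynthetic cuts, in order: the C4–O acyl bond (vanillate); C3–O and C2=C3 of the five-membered ring (epoxide/hydride, ring-closing metathesis); C8a–C1 (enolate allylation); C3a–C3 (carbometalative opening of an oxygen bridge); C6–CH3 (Grignard addition); last, C4–C5 and C7–C8 together.
Enabling feature (azulene numbering): in the seven-membered ring the oxygen-bearing carbons C4 and C8 stand on either side of the C3a–C8a bond, C8a carries a methyl group, and C6, the middle of the remaining C5–C6–C7 arc, is functionalised. C4–C3a–C8a(CH3)–C8 plus one oxygen is therefore 3-methylfuran, and C5–C6–C7 is a 2-oxyallyl cation.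
Forward order: the seven-membered ring is made first, as an 8-oxabicyclo[3.2.1]octenone. The bridge is opened at C8–O so its oxygen stays on C4, C8 is re-oxidised, the C6 carbinol is dehydrated to the enone, and C8a is allylated. The five-membered ring closes last by metathesis; the carbinol and the ester follow.
Stereochemistry: the cycloadduct is racemic and the series is resolved at the C4 alcohol as O-methylmandelates. C4 relays C3a (exo carbometalation, cis to the bridge oxygen), C3a relays C8a (allylation anti to the side chain, trans ring fusion), and the C4 hydroxyl relays C3 (directed epoxidation, hydride opening).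

Key step: step 1

Remark: the azulene numbering of the target is used for all carbocyclic intermediates. α is the face carrying the C4 oxygen and β the opposite face. Compounds 4, 5, 6 and 9 are racemates drawn as the enantiomer that is carried on.

Step 1
Reactants: 1 3-methylfuran; 2 1,1,3,3-tetrabromoacetone
Product: 5 rac-(1R,5S)-6-methyl-8-oxabicyclo[3.2.1]oct-6-en-3-one, via zinc 1,3-dibromo-2-oxyallyl cation 3 (not isolated), via 2,4-dibromo cycloadduct 4 (not isolated)
Conditions: Zn–Cu couple, THF, −10 → 25 °C; then Zn–Cu couple, NH4Cl, MeOH, 25 °C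
Reagents that add atoms: none
Why: Zn–Cu transfers two electrons to 2, and loss of bromide from the resulting zinc enolate gives the 1,3-dibromo-2-oxyallyl cation 3, a two-electron, three-carbon partner. It combines with the four π electrons of the diene unit C8=C8a–C3a=C4 of 1 in a (4+3) cycloaddition that forms C7–C8 and C4–C5, either in concert or by attack of the more nucleophilic furan carbon next to the methyl group followed by fast collapse of the zinc enolate onto the oxocarbenium ion; the closest known reaction type is the reductive polybromoketone–furan (4+3) cycloaddition that gives 8-oxabicyclo[3.2.1]oct-6-en-3-ones. The seven-membered carbocycle closes by this intermolecular cycloaddition, both termini of the cation bonding to the two α-carbons of the furan, and the furan oxygen is left as a one-atom bridge, so the tetrahydropyranone ring of the bicycle closes in the same event. The bridgehead centres C4 and C8 arise together and their cis relation is fixed by suprafacial bonding on one face of the planar furan, while the absolute sense is not controlled, so 5 is racemic until step 4. Because 3 is symmetric no regiochemistry arises, and the selectivity needed is cycloaddition over electrophilic substitution at a furan α-position, which the two bromine substituents (a more electrophilic, longer-lived cation) and the tightly bound zinc–oxygen terminus secure. The C–Br centres of 4 need no control, since Zn–Cu and NH4Cl in MeOH then replace both bromines by hydrogen.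

Step 2
Reactants: 5 rac-(1R,5S)-6-methyl-8-oxabicyclo[3.2.1]oct-6-en-3-one
Product: 6 rac-(1R,3R,5S)-3,6-dimethyl-8-oxabicyclo[3.2.1]oct-6-en-3-ol (endo hydroxyl; exo methyl)
Conditions: MeMgBr, THF, −78 → 0 °C
Reagents that add atoms: methylmagnesium bromide, C[Mg]Br
Why: Grignard 1,2-addition at low temperature outruns enolisation of the β-alkoxy ketone; the reagent comes in along the open equatorial (exo) trajectory, away from the C3a=C8a bridge, so the methyl group ends exo and the hydroxyl endo (a centre that step 10 erases), which places the C6 methyl of the target and masks the ketone for step 3.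

Step 3
Reactants: 6 rac-(1R,3R,5S)-3,6-dimethyl-8-oxabicyclo[3.2.1]oct-6-en-3-ol; 7 2-bromo-3-methylbut-1-ene
Product: 9 rac-(1S,3R,4R)-1,5-dimethyl-4-(3-methylbut-1-en-2-yl)cyclohept-5-ene-1,3-diol (C4-OH α; C3a side chain α; C6-OH β), via (3-methylbut-1-en-2-yl)magnesium bromide 8 (not isolated)
Conditions: 7, Mg, THF, 45 °C; then 6, FeCl3 (10 mol %), THF, 0 → 25 °C
Reagents that add atoms: none
Why: Proposed new method: FeCl3 is reduced by 8 to a low-valent alkenyl ferrate that should add syn across the strained C3a=C8a bond from the exo face (the face of the oxygen bridge), carbon going to the unsubstituted C3a and iron to the methyl-bearing C8a, after which syn β-alkoxide elimination of the C8–O bond relieves the ring strain and leaves the bridge oxygen as the C4 alkoxide cis to the new side chain, which sets C3a; the closest known reaction type is the iron-catalysed carbomagnesiation/ring opening of 8-oxabicyclo[3.2.1]oct-6-enes having a 1,2-disubstituted alkene with aryl and alkenyl Grignard reagents, and what is new is the trisubstituted alkene, for which the methyl group should reinforce the regiochemistry (bond formation at the CH terminus) while the transient tertiary alkyl–iron species is drained at once by the elimination.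

Step 4
Reactants: 9 rac-(1S,3R,4R)-1,5-dimethyl-4-(3-methylbut-1-en-2-yl)cyclohept-5-ene-1,3-diol
Product: 10 C4 (S)-O-methylmandelate of the 4R diol (single diastereomer)
Conditions: (S)-O-methylmandelic acid, DCC, DMAP (cat.), CH2Cl2, 0 → 25 °C; separation of the diastereomers on silica gel
Reagents that add atoms: (S)-O-methylmandelic acid, CO[C@H](C(=O)O)c1ccccc1
Why: Steglich esterification acylates only the secondary C4 hydroxyl and turns the racemate into two diastereomeric esters whose difference lies next to the ester bond, so they should separate on silica gel (classical resolution); the ester of the 4R alcohol is kept and its configuration is to be secured by the shielding model for O-methylmandelates or by X-ray analysis, which fixes the absolute configuration of the whole series.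

Step 5
Reactants: 10 C4 (S)-O-methylmandelate of the 4R diol
Product: 11 (1S,3R,4R)-1,5-dimethyl-4-(3-methylbut-1-en-2-yl)cyclohept-5-ene-1,3-diol (single enantiomer)
Conditions: K2CO3 (cat.), MeOH, 25 °C
Reagents that add atoms: none
Why: Base-catalysed transesterification frees the alcohol under conditions that touch neither alkene nor any ring stereocentre.

Step 6
Reactants: 11 (1S,3R,4R)-1,5-dimethyl-4-(3-methylbut-1-en-2-yl)cyclohept-5-ene-1,3-diol
Product: 12 C4 tert-butyldimethylsilyl ether of 11 (C6-OH free)
Conditions: TBSOTf (1.05 equiv), 2,6-lutidine, CH2Cl2, −78 °C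
Reagents that add atoms: tert-butyldimethylsilyl triflate, CC(C)(C)[Si](C)(C)OS(=O)(=O)C(F)(F)F
Why: Silyl ether formation with the triflate at −78 °C takes the secondary hydroxyl ahead of the tertiary one; the ether keeps O4 from re-closing the bridge onto C8 in step 7, from being oxidised in step 9 and from being allylated in step 11.

Step 7
Reactants: 12 C4 tert-butyldimethylsilyl ether of 11
Product: 13 8β,8aβ-epoxide of 12
Conditions: mCPBA (1.0 equiv), CH2Cl2, 0 °C
Reagents that add atoms: 3-chloroperoxybenzoic acid, OOC(=O)c1cccc(Cl)c1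
Why: Prilezhaev epoxidation picks the electron-richer trisubstituted ring alkene over the hindered 1,1-disubstituted side-chain alkene (the selectivity known from limonene); attack is expected on the β face, anti to the two α substituents and guided by hydrogen bonding to the β C6 hydroxyl, but the face is of no consequence because C8 and C8a are both flattened later.

Step 8
Reactants: 13 8β,8aβ-epoxide of 12
Product: 14 C8β secondary alcohol with C8a-H (mixture of C8a epimers; C6-OH free; C4-OTBS)
Conditions: Cp2TiCl2 (10 mol %), Mn, 2,4,6-collidine·HCl, 1,4-cyclohexadiene, THF, 25 °C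
Reagents that add atoms: none
Why: Titanocene-catalysed reductive epoxide opening: trivalent titanium (Cp2TiCl, formed from Cp2TiCl2 and Mn) cleaves the C8a–O bond homolytically to the tertiary radical, which takes a hydrogen atom from cyclohexadiene, so oxygen stays on C8 (the anti-Markovnikov alcohol) without a borane that would attack the side-chain alkene first; the C8a epimers converge in step 11.

Step 9
Reactants: 14 C8β secondary alcohol
Product: 15 C8 ketone with tertiary C6 hydroxyl (β-hydroxy ketone; C8a epimers)
Conditions: Dess–Martin periodinane, CH2Cl2, 0 → 25 °C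
Reagents that add atoms: none
Why: Dess–Martin oxidation converts the only secondary alcohol into the C8 ketone under near-neutral conditions that leave the tertiary aldol-type hydroxyl, the silyl ether and the alkene alone.

Step 10
Reactants: 15 C8 ketone with tertiary C6 hydroxyl
Product: 17 5-(tert-butyldimethylsilyloxy)-3,7-dimethyl-6-(3-methylbut-1-en-2-yl)cyclohept-2-en-1-one (C4-OTBS α; C3a side chain α; C8a epimers), via C6 mesylate 16 (not isolated)
Conditions: MsCl, Et3N, CH2Cl2, 0 → 25 °C
Reagents that add atoms: none
Why: Mesylation of the tertiary β-hydroxyl followed by E1cB elimination through the C7 enolate gives the conjugated C6=C7 enone irreversibly, avoiding the retro-aldol path that is open under reversible base catalysis.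

Step 11
Reactants: 17 5-(tert-butyldimethylsilyloxy)-3,7-dimethyl-6-(3-methylbut-1-en-2-yl)cyclohept-2-en-1-one
Product: 19 7-allyl-5-(tert-butyldimethylsilyloxy)-3,7-dimethyl-6-(3-methylbut-1-en-2-yl)cyclohept-2-en-1-one (C8a allyl β; C8a methyl α), via lithium cross-conjugated dienolate 18 (not isolated)
Conditions: LiN(iPr)2, THF, −78 °C; then allyl bromide, DMPU, −78 → −30 °C
Reagents that add atoms: allyl bromide, C=CCBr
Why: Kinetic deprotonation of an enone occurs at α′, here C8a because C7 is vinylic, and SN2 allylation of the cross-conjugated dienolate takes place anti to the C3a side chain, which stands pseudoaxial to avoid allylic strain with the C8a methyl group, so the allyl group enters on the β face and the quaternary centre is set with methyl α (trans relation of C1 and C3).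

Step 12
Reactants: 19 7-allyl-5-(tert-butyldimethylsilyloxy)-3,7-dimethyl-6-(3-methylbut-1-en-2-yl)cyclohept-2-en-1-one
Product: 20 trans-fused 4α-(tert-butyldimethylsilyloxy)-3-isopropyl-6,8a-dimethyl-3a,4,5,8a-tetrahydroazulen-8(1H)-one (C2=C3 alkene; H3a β; C8a methyl α)
Conditions: second-generation Grubbs catalyst (5 mol %), CH2Cl2, 40 °C
Reagents that add atoms: none
Why: Ring-closing metathesis: the catalyst loads on the monosubstituted allyl alkene and closes onto the neighbouring 1,1-disubstituted alkene, a five-membered ring closure helped by the quaternary centre, while the electron-poor trisubstituted enone is inert.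

Step 13
Reactants: 20 trans-fused silyloxy hydroazulenone
Product: 21 4α-hydroxy-3-isopropyl-6,8a-dimethyl-3a,4,5,8a-tetrahydroazulen-8(1H)-one
Conditions: HF·pyridine, THF, 0 → 25 °C
Reagents that add atoms: none
Why: Fluoride-mediated desilylation in an acidic medium avoids the alkoxide that could trigger vinylogous retro-aldol cleavage or elimination in the δ-oxy enone.

Step 14
Reactants: 21 4α-hydroxy-3-isopropyl-6,8a-dimethyl-3a,4,5,8a-tetrahydroazulen-8(1H)-one
Product: 22 2α,3α-epoxide of 21
Conditions: VO(acac)2 (5 mol %), tBuOOH, CH2Cl2, 0 → 25 °C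
Reagents that add atoms: tert-butyl hydroperoxide, CC(C)(C)OO
Why: Vanadium-catalysed hydroxyl-directed epoxidation: the vanadate ester of the α C4 homoallylic alcohol delivers the peroxide oxygen intramolecularly to the α face of C2=C3, against the steric bias of the angular methyl group, which sets C3 (oxygen α); the enone alkene is too electron-poor to react.

Step 15
Reactants: 22 2α,3α-epoxide of 21
Product: 23 3α,4α,8-triol with C6=C7 alkene (C8 epimers)
Conditions: LiAlH4, THF, 0 → 65 °C
Reagents that add atoms: none
Why: Hydride opens the trisubstituted epoxide by SN2 attack at the less substituted C2, so the C3–O bond and its configuration are kept as the tertiary carbinol, and the β-methyl enone is reduced 1,2 to the allylic alcohol in the same operation (the C8 epimers are irrelevant).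

Step 16
Reactants: 23 3α,4α,8-triol
Product: 24 (3R,3aS,4R,8aS)-3,4-dihydroxy-3-isopropyl-6,8a-dimethyl-2,3,3a,4,5,8a-hexahydroazulen-8(1H)-one
Conditions: MnO2, CH2Cl2, 25 °C
Reagents that add atoms: none
Why: MnO2 oxidises only the allylic C8 alcohol, which tells it apart from the saturated secondary C4 and tertiary C3 hydroxyls without protecting groups.

Step 17
Reactants: 25 vanillic acid
Product: 27 4-(tert-butyldimethylsilyloxy)-3-methoxybenzoic acid, via bis-silylated vanillic acid 26 (not isolated)
Conditions: TBSCl (2.2 equiv), imidazole, DMF, 25 °C; then AcOH–THF–H2O, 25 °C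
Reagents that add atoms: tert-butyldimethylsilyl chloride, CC(C)(C)[Si](C)(C)Cl
Why: Exhaustive silylation followed by hydrolysis of the far more labile silyl ester leaves the phenol masked and the acid free.

Step 18
Reactants: 24 (3R,3aS,4R,8aS)-3,4-dihydroxy-3-isopropyl-6,8a-dimethyl-2,3,3a,4,5,8a-hexahydroazulen-8(1H)-one; 27 4-(tert-butyldimethylsilyloxy)-3-methoxybenzoic acid
Product: 28 C4 ester of 24 with 27 (phenol silyl ether of the target)
Conditions: DCC, DMAP, CH2Cl2, 0 → 25 °C
Reagents that add atoms: none
Why: Steglich esterification acylates the secondary C4 hydroxyl with retention, the tertiary C3 hydroxyl being too hindered, under conditions mild enough for the base-sensitive δ-acyloxy enone.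

Step 19
Reactants: 28 phenol silyl ether of the target
Product: 29 (3R,3aS,4R,8aS)-3-hydroxy-3-isopropyl-6,8a-dimethyl-8-oxo-1,2,3,3a,4,5,8,8a-octahydroazulen-4-yl 4-hydroxy-3-methoxybenzoate (CNP0136950.1)
Conditions: Bu4NF, AcOH, THF, 0 °C
Reagents that add atoms: none
Why: Aryl silyl ethers are cleaved rapidly by fluoride, and buffering with AcOH keeps the medium from eliminating the vanillate through the extended enolate.

Compound list
1 | 3-methylfuran | Cc1ccoc1 | starting material
2 | 1,1,3,3-tetrabromoacetone | BrC(Br)C(=O)C(Br)Br | starting material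
3 | zinc 1,3-dibromo-2-oxyallyl cation | Br[CH+]C(=CBr)O[Zn]Br | intermediate
4 | 2,4-dibromo-6-methyl-8-oxabicyclo[3.2.1]oct-6-en-3-one (racemic; C–Br epimers) | O1[C@@H]2C(Br)C(=O)C(Br)[C@H]1C(C)=C2 | intermediate
5 | rac-(1R,5S)-6-methyl-8-oxabicyclo[3.2.1]oct-6-en-3-one | O1[C@@H]2CC(=O)C[C@H]1C(C)=C2 | intermediate
6 | rac-(1R,3R,5S)-3,6-dimethyl-8-oxabicyclo[3.2.1]oct-6-en-3-ol | O1[C@@H]2C[C@@](C)(O)C[C@H]1C(C)=C2 | intermediate
7 | 2-bromo-3-methylbut-1-ene | C=C(Br)C(C)C | starting material
8 | (3-methylbut-1-en-2-yl)magnesium bromide | CC(C)C(=C)[Mg]Br | intermediate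
9 | rac-(1S,3R,4R)-1,5-dimethyl-4-(3-methylbut-1-en-2-yl)cyclohept-5-ene-1,3-diol | O[C@@H]1C[C@@](C)(O)CC=C(C)[C@@H]1C(=C)C(C)C | intermediate
10 | C4 (S)-O-methylmandelate of the 4R diol | CO[C@H](C(=O)O[C@@H]1C[C@@](C)(O)CC=C(C)[C@@H]1C(=C)C(C)C)c1ccccc1 | intermediate
11 | (1S,3R,4R)-1,5-dimethyl-4-(3-methylbut-1-en-2-yl)cyclohept-5-ene-1,3-diol (single enantiomer) | O[C@@H]1C[C@@](C)(O)CC=C(C)[C@@H]1C(=C)C(C)C | intermediate
12 | C4 tert-butyldimethylsilyl ether of 11 | CC(C)(C)[Si](C)(C)O[C@@H]1C[C@@](C)(O)CC=C(C)[C@@H]1C(=C)C(C)C | intermediate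
13 | 8β,8aβ-epoxide of 12 | CC(C)(C)[Si](C)(C)O[C@@H]1C[C@@](C)(O)C[C@H]2O[C@@]2(C)[C@@H]1C(=C)C(C)C | intermediate
14 | C8β alcohol (C8a epimers) | CC(C)(C)[Si](C)(C)O[C@@H]1C[C@@](C)(O)C[C@@H](O)C(C)[C@@H]1C(=C)C(C)C | intermediate
15 | C8 ketone with tertiary C6 hydroxyl (C8a epimers) | CC(C)(C)[Si](C)(C)O[C@@H]1C[C@@](C)(O)CC(=O)C(C)[C@@H]1C(=C)C(C)C | intermediate
16 | C6 mesylate of 15 | CC(C)(C)[Si](C)(C)O[C@@H]1C[C@@](C)(OS(C)(=O)=O)CC(=O)C(C)[C@@H]1C(=C)C(C)C | intermediate
17 | 5-(tert-butyldimethylsilyloxy)-3,7-dimethyl-6-(3-methylbut-1-en-2-yl)cyclohept-2-en-1-one (C8a epimers) | CC(C)(C)[Si](C)(C)O[C@@H]1CC(C)=CC(=O)C(C)[C@@H]1C(=C)C(C)C | intermediate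
18 | lithium cross-conjugated dienolate of 17 | [Li]OC1=C(C)[C@H](C(=C)C(C)C)[C@H](O[Si](C)(C)C(C)(C)C)CC(C)=C1 | intermediate
19 | 7-allyl-5-(tert-butyldimethylsilyloxy)-3,7-dimethyl-6-(3-methylbut-1-en-2-yl)cyclohept-2-en-1-one (allyl β; methyl α) | CC(C)(C)[Si](C)(C)O[C@@H]1CC(C)=CC(=O)[C@@](C)(CC=C)[C@@H]1C(=C)C(C)C | intermediate
20 | trans-fused 4α-(tert-butyldimethylsilyloxy)-3-isopropyl-6,8a-dimethyl-3a,4,5,8a-tetrahydroazulen-8(1H)-one | CC(C)(C)[Si](C)(C)O[C@@H]2CC(C)=CC(=O)[C@@]3(C)CC=C(C(C)C)[C@H]23 | intermediate
21 | 4α-hydroxy-3-isopropyl-6,8a-dimethyl-3a,4,5,8a-tetrahydroazulen-8(1H)-one | O[C@@H]2CC(C)=CC(=O)[C@@]3(C)CC=C(C(C)C)[C@H]23 | intermediate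
22 | 2α,3α-epoxide of 21 | O[C@@H]2CC(C)=CC(=O)[C@@]3(C)C[C@@H]4O[C@]4(C(C)C)[C@H]23 | intermediate
23 | 3α,4α,8-triol (C8 epimers) | O[C@@H]2CC(C)=CC(O)[C@@]3(C)CC[C@@](O)(C(C)C)[C@H]23 | intermediate
24 | (3R,3aS,4R,8aS)-3,4-dihydroxy-3-isopropyl-6,8a-dimethyl-2,3,3a,4,5,8a-hexahydroazulen-8(1H)-one | O[C@@H]2CC(C)=CC(=O)[C@@]3(C)CC[C@@](O)(C(C)C)[C@H]23 | intermediate
25 | vanillic acid | COc1cc(C(=O)O)ccc1O | starting material
26 | tert-butyldimethylsilyl 4-(tert-butyldimethylsilyloxy)-3-methoxybenzoate | COc1cc(C(=O)O[Si](C)(C)C(C)(C)C)ccc1O[Si](C)(C)C(C)(C)C | intermediate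
27 | 4-(tert-butyldimethylsilyloxy)-3-methoxybenzoic acid | COc1cc(C(=O)O)ccc1O[Si](C)(C)C(C)(C)C | intermediate
28 | phenol tert-butyldimethylsilyl ether of the target | COc1cc(C(=O)O[C@@H]2CC(C)=CC(=O)[C@@]3(C)CC[C@@](O)(C(C)C)[C@H]23)ccc1O[Si](C)(C)C(C)(C)C | intermediate
29 | (3R,3aS,4R,8aS)-3-hydroxy-3-isopropyl-6,8a-dimethyl-8-oxo-1,2,3,3a,4,5,8,8a-octahydroazulen-4-yl 4-hydroxy-3-methoxybenzoate | COc1cc(C(=O)O[C@@H]2CC(C)=CC(=O)[C@@]3(C)CC[C@@](O)(C(C)C)[C@H]23)ccc1O | target

Total step count: 19. Longest linear sequence: 18 (steps 1–16, 18, 19).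

Steps most likely to fail

Step 3. Carbometalation of the trisubstituted alkene may be too slow, so that homocoupling of the Grignard reagent or plain recovery of the substrate takes over, or carbon may be delivered with poor regiocontrol.
- The fallback sets out from 6, returns at 9, and makes the alkene electrophilic first.
- SeO2 in dioxane at 80 °C oxidises the only usable allylic position, the methyl group (the bridgehead C–H bonds cannot take part), to rac-3-hydroxy-3-methyl-8-oxabicyclo[3.2.1]oct-6-ene-6-carbaldehyde F1.
- The cuprate made from 8 and CuBr·SMe2 adds 1,4 to C3a from the exo face, and the resulting enolate expels the C8–O bond of the bridge (E1cB). This gives rac-4,6-dihydroxy-4-methyl-7-(3-methylbut-1-en-2-yl)cyclohept-1-ene-1-carbaldehyde F2 with the same cis relation of side chain and C4 hydroxyl.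
- Luche reduction (NaBH4, CeCl3·7H2O, MeOH) gives rac-5-(hydroxymethyl)-1-methyl-4-(3-methylbut-1-en-2-yl)cyclohept-5-ene-1,3-diol F3.
- SO3·pyridine in THF converts the primary allylic hydroxyl into the allylic hydrogen sulfate F4, which LiAlH4 reduces in the same flask to the methyl group without allylic shift, giving 9.

Step 11. Slow deprotonation at the hindered tertiary α′ position and slow alkylation of the tetrasubstituted dienolate leave time for proton transfer to the extended dienolate. That would bring loss of the C4 silyloxy group, and facial selectivity may also be incomplete.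
- The fallback sets out from 17 and returns at 19.
- The dienolate is trapped on oxygen at −78 °C with allyl chloroformate, a fast reaction, to give the allyl dienol carbonate F5.
- Pd(PPh3)4 (zerovalent palladium) in THF at 25 °C then ionises it, CO2 is lost, and the enolate/π-allyl pair recombines at C8a under neutral conditions (Tsuji decarboxylative allylation).
- A chiral phosphinooxazoline ligand can replace PPh3 to reinforce β-face attack.

Step 14. Oxygen delivery to the α face has to overcome shielding by the angular methyl group. A sluggish directed reaction would let undirected β-face epoxidation or oxidation of the C4 alcohol compete.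
- The fallback sets out from 21, returns at 24, and tethers the oxygen instead.
- Boc2O and DMAP give the C4 tert-butyl carbonate F6.
- IBr in toluene at −78 °C forms the iodonium ion on the open β face, and the carbonate oxygen closes onto the tertiary C3 from the α face (iodocarbonate cyclisation) to give the 2β-iodo 3α,4α-cyclic carbonate F7.
- Bu3SnH and AIBN in toluene at 80 °C remove the iodine to give the 3α,4α-cyclic carbonate F8.
- K2CO3 in MeOH releases 24, which also makes steps 15 and 16 unnecessary.

Further compounds
F1 | step 3 | rac-3-hydroxy-3-methyl-8-oxabicyclo[3.2.1]oct-6-ene-6-carbaldehyde | O1[C@@H]2C[C@@](C)(O)C[C@H]1C(C=O)=C2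
F2 | step 3 | rac-4,6-dihydroxy-4-methyl-7-(3-methylbut-1-en-2-yl)cyclohept-1-ene-1-carbaldehyde | O[C@@H]1C[C@@](C)(O)CC=C(C=O)[C@@H]1C(=C)C(C)C
F3 | step 3 | rac-5-(hydroxymethyl)-1-methyl-4-(3-methylbut-1-en-2-yl)cyclohept-5-ene-1,3-diol | O[C@@H]1C[C@@](C)(O)CC=C(CO)[C@@H]1C(=C)C(C)C
F4 | step 3 | allylic hydrogen sulfate of F3 | O[C@@H]1C[C@@](C)(O)CC=C(COS(=O)(=O)O)[C@@H]1C(=C)C(C)C
F5 | step 11 | allyl dienol carbonate of 17 | C=CCOC(=O)OC1=C(C)[C@H](C(=C)C(C)C)[C@H](O[Si](C)(C)C(C)(C)C)CC(C)=C1
F6 | step 14 | C4 tert-butyl carbonate of 21 | CC(C)(C)OC(=O)O[C@@H]2CC(C)=CC(=O)[C@@]3(C)CC=C(C(C)C)[C@H]23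
F7 | step 14 | 2β-iodo 3α,4α-cyclic carbonate | O=C1O[C@@H]2CC(C)=CC(=O)[C@@]3(C)C[C@@H](I)[C@@](O1)(C(C)C)[C@H]23
F8 | step 14 | 3α,4α-cyclic carbonate of 24 | O=C1O[C@@H]2CC(C)=CC(=O)[C@@]3(C)CC[C@@](O1)(C(C)C)[C@H]23
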